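## Retrosynthetic overview

1. The target comes from C9‑O‑angeloylation and deboronation of a 7,8‑O‑phenylboronate. Its tertiary C7–O bond and the exocyclic methylene arise together from a boron‑tethered SN2′ hydroxylation of a 13‑ammonio 7(11)‑butenolide, with the oxygen delivered from O8.
2. That butenolide comes from an intramolecular Nozaki–Hiyama–Kishi reaction of a Z‑enol triflate (C7) onto the C6 enal, followed by lactonisation.
3. The enol triflate comes from a β‑keto ester, made from a Weinreb amide and the enolate of methyl 3‑(dimethylamino)propanoate (C11–C13).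
4. The Z C1=C10 alkene comes from a Wittig reaction of a D‑tartrate‑derived methyl ketone (C7–C10, stereocentres C8/C9) with a C1–C6 ylide made from 5‑chloropent‑1‑yne (E C4=C5 by carboalumination).
5. Ring order: dioxolane (from the tartrate), then ten‑membered carbocycle and butenolide in one step, then a temporary dioxaborolane, then the α‑methylene hydroxy lactone.

Assumption: atom labels follow germacranolide numbering (C6 lactone CH–O, C7 tertiary carbinol, C8/C9 diol carbons, C11=C13 exocyclic alkene, C12 lactone carbonyl, C14/C15 methyls on C10/C4), and the macrocycles are named on that skeleton.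

## Route

Step 1
Reactants: 1 dimethyl (4S,5S)-2,2-dimethyl-1,3-dioxolane-4,5-dicarboxylate (dimethyl 2,3-O-isopropylidene-D-tartrate)
Product: 2 (4S,5S)-N4,N5-dimethoxy-N4,N5,2,2-tetramethyl-1,3-dioxolane-4,5-dicarboxamide
Conditions: MeNH(OMe)·HCl (3 equiv), iPrMgCl (6 equiv), THF, −20 to 0 °C
Reagents that add atoms: N,O-dimethylhydroxylamine hydrochloride (CNOC.Cl)
Why: Ester aminolysis by the chloromagnesium amide of N,O-dimethylhydroxylamine (Weinreb amide formation); C8 and C9 are not touched.

Step 2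
Reactants: 2 bis-Weinreb amide
Product: 3 (4S,5S)-5-acetyl-N-methoxy-N,2,2-trimethyl-1,3-dioxolane-4-carboxamide
Conditions: MeMgBr (1.1 equiv), THF, −15 °C; aq. NH4Cl
Reagents that add atoms: methylmagnesium bromide (C[Mg]Br)
Why: Weinreb ketone synthesis as a desymmetrising mono-addition; the chelated, anionic adduct of the first amide survives to the quench and slows attack on the second amide, giving the C10 methyl ketone (C14) with C8/C9 intact.

Step 3
Reactants: 4 5-chloropent-1-yne
Product: 7 (2E)-6-chloro-3-methylhex-2-en-1-ol, via alkenylalane 5 (not isolated), via lithium alanate 6 (not isolated)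
Conditions: AlMe3 (2 equiv), Cp2ZrCl2 (20 mol %), CH2Cl2, 0 °C to rt; n-BuLi, THF, −78 °C; (CH2O)n, −78 °C to rt; aq. HCl
Reagents that add atoms: trimethylaluminium (C[Al](C)C); formaldehyde, used as paraformaldehyde (C=O)
Why: Negishi zirconium-catalysed carboalumination adds methyl and aluminium syn across the alkyne (methyl to the internal carbon), fixing the E geometry of C4=C5; the alanate is hydroxymethylated with retention to install C6.

Step 4
Reactants: 7 (2E)-6-chloro-3-methylhex-2-en-1-ol
Product: 8 tert-butyl{[(2E)-6-chloro-3-methylhex-2-en-1-yl]oxy}dimethylsilane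
Conditions: TBSCl, imidazole, CH2Cl2, rt
Reagents that add atoms: tert-butyldimethylsilyl chloride (CC(C)(C)[Si](C)(C)Cl)
Why: Standard silyl ether protection of the primary allylic alcohol so that it survives ylide, enolate and triflation chemistry.

Step 5
Reactants: 8 silyl ether chloride
Product: 10 [(4E)-6-(tert-butyldimethylsilyloxy)-4-methylhex-4-en-1-yl]triphenylphosphonium iodide, via alkyl iodide 9 (not isolated)
Conditions: NaI, PPh3, MeCN, reflux
Reagents that add atoms: sodium iodide ([Na+].[I-]); triphenylphosphine (c1ccc(cc1)P(c1ccccc1)c1ccccc1)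
Why: Finkelstein exchange followed by SN2 quaternisation of triphenylphosphine at the primary carbon.

Step 6
Reactants: 10 phosphonium iodide; 3 keto amide
Product: 12 (4S,5R)-5-[(2Z,6E)-8-(tert-butyldimethylsilyloxy)-6-methylocta-2,6-dien-2-yl]-N-methoxy-N,2,2-trimethyl-1,3-dioxolane-4-carboxamide, via phosphorus ylide 11 (not isolated)
Conditions: NaN(SiMe3)2, THF, −78 to 0 °C; then 3, −78 °C to rt
Reagents that add atoms: none
Why: Wittig olefination; non-stabilised ylides and α-alkoxy methyl ketones react under lithium-free conditions through the cis-oxaphosphetane to give the Z-trisubstituted allylic ether, so C9 ends cis to C2 across C1=C10, and the Weinreb amide is inert to the ylide at low temperature.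

Step 7
Reactants: 12 Weinreb amide diene; 13 methyl 3-(dimethylamino)propanoate
Product: 15 methyl 3-{(4S,5R)-5-[(2Z,6E)-8-(tert-butyldimethylsilyloxy)-6-methylocta-2,6-dien-2-yl]-2,2-dimethyl-1,3-dioxolan-4-yl}-2-[(dimethylamino)methyl]-3-oxopropanoate, via lithium enolate 14 (not isolated)
Conditions: 13, LiN(iPr)2, THF, −78 °C; then 12, −78 to −40 °C; aq. NH4Cl; used crude
Reagents that add atoms: none
Why: Claisen-type C-acylation of an ester enolate by a Weinreb amide; the chelated adduct prevents over-addition, and the β-amino enolate (a classical acrylate α-anion equivalent) does not eliminate because an amide is a poor leaving group; C11 is formed as an inconsequential epimer mixture.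

Step 8
Reactants: 15 β-keto ester
Product: 17 methyl (2Z)-3-{(4S,5R)-5-[(2Z,6E)-8-(tert-butyldimethylsilyloxy)-6-methylocta-2,6-dien-2-yl]-2,2-dimethyl-1,3-dioxolan-4-yl}-2-[(dimethylamino)methyl]-3-[(trifluoromethanesulfonyl)oxy]prop-2-enoate, via sodium enolate 16 (not isolated)
Conditions: NaH, THF, 0 °C; PhNTf2, THF/DMF, 0 °C to rt
Reagents that add atoms: N-phenylbis(trifluoromethanesulfonimide) (O=S(=O)(N(c1ccccc1)S(=O)(=O)C(F)(F)F)C(F)(F)F)
Why: O-triflation of the chelated sodium enolate; chelation between the two carbonyl oxygens holds the enolate oxygen cis to the ester, giving the Z enol triflate (OTf cis to CO2Me) needed for later lactonisation, and PhNTf2 does not react with the tertiary amine.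

Step 9
Reactants: 17 enol triflate silyl ether
Product: 18 methyl (2Z)-2-[(dimethylamino)methyl]-3-{(4S,5R)-5-[(2Z,6E)-8-hydroxy-6-methylocta-2,6-dien-2-yl]-2,2-dimethyl-1,3-dioxolan-4-yl}-3-[(trifluoromethanesulfonyl)oxy]prop-2-enoate
Conditions: HF·pyridine, pyridine, THF, 0 °C
Reagents that add atoms: none
Why: Fluoride cleavage of the primary allylic silyl ether; the acetonide and the enol triflate are stable to buffered HF.

Step 10
Reactants: 18 allylic alcohol
Product: 19 methyl (2Z)-2-[(dimethylamino)methyl]-3-{(4S,5R)-2,2-dimethyl-5-[(2Z,6E)-6-methyl-8-oxoocta-2,6-dien-2-yl]-1,3-dioxolan-4-yl}-3-[(trifluoromethanesulfonyl)oxy]prop-2-enoate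
Conditions: Dess–Martin periodinane, NaHCO3, CH2Cl2, 0 °C
Reagents that add atoms: none
Why: Dess–Martin oxidation of the allylic alcohol to the E-enal (C6) under buffered, non-isomerising conditions that tolerate the tertiary amine.

Step 11
Reactants: 19 enal enol triflate
Product: 21 (6S,8R,9R)-13-(dimethylamino)-8,9-(isopropylidenedioxy)germacra-1(10)Z,4E,7(11)-trien-12,6-olide, via hydroxy ester 20 (not isolated)
Conditions: CrCl2 (8 equiv), NiCl2 (2 mol %), degassed DMF/THF, slow addition to 0.003 M, rt; aqueous work-up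
Reagents that add atoms: none
Why: Intramolecular Nozaki–Hiyama–Kishi reaction; zerovalent nickel inserts into the vinyl triflate, transmetalation to chromium gives a vinylchromium that adds 1,2 to the enal, and the C6 alkoxide, cis to the ester, closes the butenolide. C6 is set under macrocyclic control with the C5 and C9 ring bonds on the same face of the planar butenolide (C8–H eclipsing C7=C11, least allylic 1,3-strain), and this isomer is also the thermodynamic one because C6–H is an epimerisable vinylogous γ-proton.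

Step 12
Reactants: 21 macrocyclic butenolide acetonide
Product: 22 (6S,8R,9R)-13-(dimethylamino)-8,9-dihydroxygermacra-1(10)Z,4E,7(11)-trien-12,6-olide
Conditions: AcOH/H2O 4:1, 45 °C; NaHCO3 work-up
Reagents that add atoms: none
Why: Acid hydrolysis of the isopropylidene acetal; the protonated amine and the butenolide are stable and no stereocentre is affected.

Step 13
Reactants: 22 amino diol butenolide
Product: 25 (6S,7S,8S,9R)-9-hydroxy-7,8-(phenylboranediyldioxy)germacra-1(10)Z,4E,11(13)-trien-12,6-olide, via 8,9-phenylboronate 23 (not isolated), via ammonium iodide 24 (not isolated)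
Conditions: PhB(OH)2 (1.2 equiv), 4 Å MS, CH2Cl2, rt; MeI (3 equiv), MeCN, rt, then evaporate; iPr2NEt (1.5 equiv), H2O (1 equiv), MeCN, 40 °C
Reagents that add atoms: phenylboronic acid (OB(O)c1ccccc1)
Why: Proposed new method: boron-tethered SN2′ hydroxylation of a butenolide Mannich salt; with the diol held as boronate 23 and the amine quaternised (24), base and one equivalent of water open the boronate to its C8–O–B(Ph)–OH form, whose amine-activated B–OH oxygen adds 5-exo to C7 of the unsaturated lactone (made more electrophilic by the ammonium group), and the enolate at once expels NMe3 (E1cB), so the hindered, normally reversible oxa-Michael step becomes irreversible, the C11=C13 methylene appears and boron ends on O7/O8 with only O9–H free; the oxygen is carried by O8 and can only enter cis to it, on the open face of the butenolide that also bears H6, which fixes C7 as S; the closest known reactions are the boronic acid hemiester oxa-Michael addition to γ-hydroxy enones and the SN2′/E1cB substitution of Morita–Baylis–Hillman-type allylic ammonium salts (last stage of an Eschenmoser methylenation).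

Step 14
Reactants: 25 boronate alcohol; 26 angelic acid, (2Z)-2-methylbut-2-enoic acid
Product: 29 (6S,7S,8S,9R)-9-angeloyloxy-7,8-dihydroxygermacra-1(10)Z,4E,11(13)-trien-12,6-olide (CNP0303917.1), via mixed anhydride 27 (not isolated), via angelate boronate 28 (not isolated)
Conditions: 26, 2,4,6-Cl3C6H2COCl, Et3N, toluene, rt; add 25, 75 °C (no DMAP); then pinacol, MeOH, rt
Reagents that add atoms: none
Why: Yamaguchi esterification; the mixed anhydride acylates the only free hydroxyl (allylic C9–OH, while O7 and O8 are masked by boron) and omitting DMAP avoids angelate-to-tiglate isomerisation; transesterification of the phenylboronate to pinacol then frees the 7,8-diol without changing any stereocentre.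

## Compound list

1 | dimethyl (4S,5S)-2,2-dimethyl-1,3-dioxolane-4,5-dicarboxylate | COC(=O)[C@H]1OC(C)(C)O[C@@H]1C(=O)OC | starting material
2 | (4S,5S)-N4,N5-dimethoxy-N4,N5,2,2-tetramethyl-1,3-dioxolane-4,5-dicarboxamide | CON(C)C(=O)[C@H]1OC(C)(C)O[C@@H]1C(=O)N(C)OC | intermediate
3 | (4S,5S)-5-acetyl-N-methoxy-N,2,2-trimethyl-1,3-dioxolane-4-carboxamide | CON(C)C(=O)[C@H]1OC(C)(C)O[C@@H]1C(C)=O | intermediate
4 | 5-chloropent-1-yne | C#CCCCCl | starting material
5 | [(1E)-5-chloro-2-methylpent-1-en-1-yl]dimethylalane | C[Al](C)/C=C(\C)CCCCl | intermediate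
6 | lithium butyl[(1E)-5-chloro-2-methylpent-1-en-1-yl]dimethylalanate | [Li+].CCCC[Al-](C)(C)/C=C(\C)CCCCl | intermediate
7 | (2E)-6-chloro-3-methylhex-2-en-1-ol | OC/C=C(\C)CCCCl | intermediate
8 | tert-butyl{[(2E)-6-chloro-3-methylhex-2-en-1-yl]oxy}dimethylsilane | CC(C)(C)[Si](C)(C)OC/C=C(\C)CCCCl | intermediate
9 | tert-butyl{[(2E)-6-iodo-3-methylhex-2-en-1-yl]oxy}dimethylsilane | CC(C)(C)[Si](C)(C)OC/C=C(\C)CCCI | intermediate
10 | [(4E)-6-(tert-butyldimethylsilyloxy)-4-methylhex-4-en-1-yl]triphenylphosphonium iodide | CC(C)(C)[Si](C)(C)OC/C=C(\C)CCC[P+](c1ccccc1)(c1ccccc1)c1ccccc1.[I-] | intermediate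
11 | [(4E)-6-(tert-butyldimethylsilyloxy)-4-methylhex-4-en-1-ylidene]triphenylphosphorane | CC(C)(C)[Si](C)(C)OC/C=C(\C)CCC=P(c1ccccc1)(c1ccccc1)c1ccccc1 | intermediate
12 | (4S,5R)-5-[(2Z,6E)-8-(tert-butyldimethylsilyloxy)-6-methylocta-2,6-dien-2-yl]-N-methoxy-N,2,2-trimethyl-1,3-dioxolane-4-carboxamide | CON(C)C(=O)[C@H]1OC(C)(C)O[C@@H]1/C(C)=C\CC/C(C)=C/CO[Si](C)(C)C(C)(C)C | intermediate
13 | methyl 3-(dimethylamino)propanoate | COC(=O)CCN(C)C | starting material
14 | lithium enolate of methyl 3-(dimethylamino)propanoate | [Li+].COC([O-])=CCN(C)C | intermediate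
15 | methyl 3-{(4S,5R)-5-[(2Z,6E)-8-(tert-butyldimethylsilyloxy)-6-methylocta-2,6-dien-2-yl]-2,2-dimethyl-1,3-dioxolan-4-yl}-2-[(dimethylamino)methyl]-3-oxopropanoate (C11 epimers) | COC(=O)C(CN(C)C)C(=O)[C@H]1OC(C)(C)O[C@@H]1/C(C)=C\CC/C(C)=C/CO[Si](C)(C)C(C)(C)C | intermediate
16 | sodium (Z)-enolate of 15 (enolate oxygen cis to the ester) | [Na+].COC(=O)/C(CN(C)C)=C(\[O-])[C@H]1OC(C)(C)O[C@@H]1/C(C)=C\CC/C(C)=C/CO[Si](C)(C)C(C)(C)C | intermediate
17 | methyl (2Z)-3-{(4S,5R)-5-[(2Z,6E)-8-(tert-butyldimethylsilyloxy)-6-methylocta-2,6-dien-2-yl]-2,2-dimethyl-1,3-dioxolan-4-yl}-2-[(dimethylamino)methyl]-3-[(trifluoromethanesulfonyl)oxy]prop-2-enoate | COC(=O)/C(CN(C)C)=C(\OS(=O)(=O)C(F)(F)F)[C@H]1OC(C)(C)O[C@@H]1/C(C)=C\CC/C(C)=C/CO[Si](C)(C)C(C)(C)C | intermediate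
18 | methyl (2Z)-2-[(dimethylamino)methyl]-3-{(4S,5R)-5-[(2Z,6E)-8-hydroxy-6-methylocta-2,6-dien-2-yl]-2,2-dimethyl-1,3-dioxolan-4-yl}-3-[(trifluoromethanesulfonyl)oxy]prop-2-enoate | COC(=O)/C(CN(C)C)=C(\OS(=O)(=O)C(F)(F)F)[C@H]1OC(C)(C)O[C@@H]1/C(C)=C\CC/C(C)=C/CO | intermediate
19 | methyl (2Z)-2-[(dimethylamino)methyl]-3-{(4S,5R)-2,2-dimethyl-5-[(2Z,6E)-6-methyl-8-oxoocta-2,6-dien-2-yl]-1,3-dioxolan-4-yl}-3-[(trifluoromethanesulfonyl)oxy]prop-2-enoate | COC(=O)/C(CN(C)C)=C(\OS(=O)(=O)C(F)(F)F)[C@H]1OC(C)(C)O[C@@H]1/C(C)=C\CC/C(C)=C/C=O | intermediate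
20 | methyl (6S,8R,9R)-13-(dimethylamino)-6-hydroxy-8,9-(isopropylidenedioxy)germacra-1(10)Z,4E,7(11)-trien-12-oate (ester cis to C6) | COC(=O)/C(CN(C)C)=C1\[C@@H](O)/C=C(\C)CC/C=C(/C)[C@H]2OC(C)(C)O[C@H]12 | intermediate
21 | (6S,8R,9R)-13-(dimethylamino)-8,9-(isopropylidenedioxy)germacra-1(10)Z,4E,7(11)-trien-12,6-olide | CN(C)CC1=C2[C@@H](OC1=O)/C=C(\C)CC/C=C(/C)[C@H]3OC(C)(C)O[C@H]23 | intermediate
22 | (6S,8R,9R)-13-(dimethylamino)-8,9-dihydroxygermacra-1(10)Z,4E,7(11)-trien-12,6-olide | CN(C)CC1=C2[C@@H](OC1=O)/C=C(\C)CC/C=C(/C)[C@@H](O)[C@@H]2O | intermediate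
23 | (6S,8R,9R)-13-(dimethylamino)-8,9-(phenylboranediyldioxy)germacra-1(10)Z,4E,7(11)-trien-12,6-olide | CN(C)CC1=C2[C@@H](OC1=O)/C=C(\C)CC/C=C(/C)[C@H]3OB(c4ccccc4)O[C@H]23 | intermediate
24 | (6S,8R,9R)-8,9-(phenylboranediyldioxy)-13-(trimethylammonio)germacra-1(10)Z,4E,7(11)-trien-12,6-olide iodide | C[N+](C)(C)CC1=C2[C@@H](OC1=O)/C=C(\C)CC/C=C(/C)[C@H]3OB(c4ccccc4)O[C@H]23.[I-] | intermediate
25 | (6S,7S,8S,9R)-9-hydroxy-7,8-(phenylboranediyldioxy)germacra-1(10)Z,4E,11(13)-trien-12,6-olide | C=C1C(=O)O[C@H]2/C=C(\C)CC/C=C(/C)[C@@H](O)[C@@H]3OB(c4ccccc4)O[C@]123 | intermediate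
26 | angelic acid, (2Z)-2-methylbut-2-enoic acid | C/C=C(/C)C(=O)O | starting material
27 | (2Z)-2-methylbut-2-enoic 2,4,6-trichlorobenzoic anhydride | C/C=C(/C)C(=O)OC(=O)c1c(Cl)cc(Cl)cc1Cl | intermediate
28 | (6S,7S,8S,9R)-9-angeloyloxy-7,8-(phenylboranediyldioxy)germacra-1(10)Z,4E,11(13)-trien-12,6-olide | C=C1C(=O)O[C@H]2/C=C(\C)CC/C=C(/C)[C@@H](OC(=O)/C(C)=C\C)[C@@H]3OB(c4ccccc4)O[C@]123 | intermediate
29 | (6S,7S,8S,9R)-9-angeloyloxy-7,8-dihydroxygermacra-1(10)Z,4E,11(13)-trien-12,6-olide (CNP0303917.1) | C=C1C(=O)O[C@H]2/C=C(\C)CC/C=C(/C)[C@@H](OC(=O)/C(C)=C\C)[C@H](O)[C@@]12O | target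

## Step count and risks

Total steps: 14. Longest linear sequence: 12 steps (4 to 29, steps 3–14); the tartrate branch (1 to 3) joins after 2 steps.

**Step 13 (the new C–O step).** Addition of oxygen to the fully substituted C7 may be slow. Competing paths are direct SN2 etherification of C13 by a free O8–H, delivery from an O9-bound boron, and vinylogous deprotonation at C6 with loss of NMe3 and substitution at C13. The boron-bound oxygen is far more easily activated by the amine base than C6–H is removed, which is why the tethered path is expected to win.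

Fallback with known chemistry: starting from 22, mCPBA (1 equiv, CH2Cl2, −78 °C) oxidises only the amine to the amine N-oxide F1. Warming (CHCl3, 40 °C) triggers the [2,3]-Meisenheimer rearrangement to the O-allyl hydroxylamine F2, forming the C7–O bond and the exocyclic methylene, with the N-oxide oxygen hydrogen-bonded to O8–H and so delivered to the same face. Zn/AcOH cleaves the N–O bond to the triol F3. PhB(OH)2 with 4 Å MS converts F3 into 25, where the route is rejoined.

**Step 11 (macrocyclic Nozaki–Hiyama–Kishi reaction).** The nucleophile is a tetrasubstituted vinylchromium and the ring is ten-membered; oligomerisation, reduction of the triflate or poor control at C6 are possible.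

Fallback: starting from 19, Pinnick oxidation (NaClO2, NaH2PO4, 2-methylbut-2-ene, t-BuOH/H2O) gives the carboxylic acid F4. 2,2′-Dipyridyl disulfide/PPh3 gives the 2-pyridyl thioester F5. A nickel/zirconium-mediated reductive acyl–vinyl coupling (NiBr2(dtbbpy), Cp2ZrCl2, Zn, DMI/THF, high dilution) closes the ring as the macrocyclic dienone ester F6. Reduction with (R)-2-methyl-CBS-oxazaborolidine/catecholborane (C7 side acting as the large group) then sets C6 by reagent control and gives 20, which lactonises to 21, where the route is rejoined.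

**Step 7 (acylation with the β-amino ester enolate).** The enolate may acylate sluggishly, and the Mannich-base β-keto ester can lose amine on handling.

Fallback: starting from 12, the lithium enolate of methyl acetate (LiN(iPr)2, THF, −78 °C) gives the unsubstituted β-keto ester F7. A Mannich reaction with dimethylmethyleneammonium iodide (CH2Cl2, rt) then installs the CH2NMe2 group and gives 15, where the route is rejoined.

## Further compounds

F1 | step 13 | (6S,8R,9R)-8,9-dihydroxy-13-(dimethylamino)germacra-1(10)Z,4E,7(11)-trien-12,6-olide N-oxide (amine N-oxide) | C[N+](C)([O-])CC1=C2[C@@H](OC1=O)/C=C(\C)CC/C=C(/C)[C@@H](O)[C@@H]2O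
F2 | step 13 | (6S,7S,8S,9R)-7-[(dimethylamino)oxy]-8,9-dihydroxygermacra-1(10)Z,4E,11(13)-trien-12,6-olide (O-allyl hydroxylamine) | C=C1C(=O)O[C@H]2/C=C(\C)CC/C=C(/C)[C@@H](O)[C@H](O)[C@@]12ON(C)C
F3 | step 13 | (6S,7S,8S,9R)-7,8,9-trihydroxygermacra-1(10)Z,4E,11(13)-trien-12,6-olide (triol) | C=C1C(=O)O[C@H]2/C=C(\C)CC/C=C(/C)[C@@H](O)[C@H](O)[C@@]12O
F4 | step 11 | carboxylic acid corresponding to enal 19 (C6 CHO oxidised to CO2H, all else unchanged) | COC(=O)/C(CN(C)C)=C(\OS(=O)(=O)C(F)(F)F)[C@H]1OC(C)(C)O[C@@H]1/C(C)=C\CC/C(C)=C/C(=O)O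
F5 | step 11 | S-(pyridin-2-yl) thioester of F4 | COC(=O)/C(CN(C)C)=C(\OS(=O)(=O)C(F)(F)F)[C@H]1OC(C)(C)O[C@@H]1/C(C)=C\CC/C(C)=C/C(=O)Sc1ccccn1
F6 | step 11 | methyl (8R,9R)-13-(dimethylamino)-8,9-(isopropylidenedioxy)-6-oxogermacra-1(10)Z,4E,7(11)-trien-12-oate (ester cis to C6) | COC(=O)/C(CN(C)C)=C1\C(=O)/C=C(\C)CC/C=C(/C)[C@H]2OC(C)(C)O[C@H]12
F7 | step 7 | methyl 3-{(4S,5R)-5-[(2Z,6E)-8-(tert-butyldimethylsilyloxy)-6-methylocta-2,6-dien-2-yl]-2,2-dimethyl-1,3-dioxolan-4-yl}-3-oxopropanoate | COC(=O)CC(=O)[C@H]1OC(C)(C)O[C@@H]1/C(C)=C\CC/C(C)=C/CO[Si](C)(C)C(C)(C)C
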